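Retrosynthetic overview
- Feature: in the 2,5-dihydro-1-benzoxepine core, the ring oxygen O1 sits on C9a, para to the acyl-bearing C7. The phenolic carbons C6 and C8 are ortho to C7, so all three aryl C–O bonds can be made by addition–elimination on a 2,4,6-trifluorophenyl ketone.
- Endgame: C6–OH and C8–OH come from C–F by SNAr with p-methoxybenzyl (PMB) alkoxide, followed by acid removal of the PMB groups and the catechol MOM groups.
- Key disconnection: O1–C9a, closed by the alkoxide of a Z-allylic alcohol chain held on C5a. The oxepine is the only ring formed; both benzene rings are bought.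
- Precursor: the C7–C(=O) bond comes from lithiation between two fluorines and Weinreb acylation. The C4–C5 bond comes from Negishi coupling of 2,4,6-trifluorobenzylzinc bromide with a Z-iodoalkene made from propargyl alcohol.

Key step: step 8

Remark: the target has no stereocentre, and its only alkene is held Z by the seven-membered ring. It is therefore achiral and has no enantiomer. The one stereochemical task is the Z geometry of the open-chain alkene, which is set in step 1.

Step 1
Reactants: 1 prop-2-yn-1-ol
Product: 3 (Z)-3-iodo-2-methylprop-2-en-1-ol, via dimagnesium alkenyl alkoxide 2 (not isolated)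
Conditions: MeMgBr (2.5 equiv), CuI (10 mol %), Et2O–THF, −10 °C → rt; then I2, 0 °C; aq. work-up
Reagents that add atoms: methylmagnesium bromide C[Mg]Br; iodine II
Why: Hydroxyl-directed, copper-catalysed anti-carbomagnesiation of the alkyne places methyl on the inner carbon and magnesium on the terminal carbon cis to the CH2O arm (five-membered O–Mg chelate), and iodinolysis of the C–Mg bond with retention fixes the Z geometry that the ring closure later needs.

Step 2
Reactants: 3 (Z)-3-iodo-2-methylprop-2-en-1-ol
Product: 4 (Z)-tert-butyl[(3-iodo-2-methylprop-2-en-1-yl)oxy]dimethylsilane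
Conditions: TBSCl, imidazole, CH2Cl2, 0 °C → rt
Reagents that add atoms: tert-butyldimethylsilyl chloride CC(C)(C)[Si](C)(C)Cl
Why: Imidazole-promoted silylation of a primary alcohol is routine and masks the acidic O–H for the organozinc and organolithium steps without touching the alkenyl iodide.

Step 3
Reactants: 5 2,4,6-trifluorobenzyl bromide; 4 (Z)-tert-butyl[(3-iodo-2-methylprop-2-en-1-yl)oxy]dimethylsilane
Product: 7 (Z)-tert-butyldimethyl{[2-methyl-4-(2,4,6-trifluorophenyl)but-2-en-1-yl]oxy}silane, via 2,4,6-trifluorobenzylzinc bromide 6 (not isolated)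
Conditions: Zn dust, LiCl, THF, 0 → 25 °C; then 4, Pd(OAc)2 (2 mol %), SPhos (4 mol %), THF, 25 °C
Reagents that add atoms: none
Why: LiCl-assisted zinc insertion into the benzylic C–Br bond and Negishi cross-coupling with the alkenyl iodide form the future C4–C5 bond with retention of the Z geometry, since oxidative addition and reductive elimination at sp2 carbon are stereoretentive and the C–F bonds and silyl ether are inert to Pd(0) and to the mild zinc reagent.

Step 4
Reactants: 8 3-(3,4-dihydroxyphenyl)propanoic acid
Product: 10 3-(3,4-dihydroxyphenyl)-N-methoxy-N-methylpropanamide, via benzotriazolyl ester 9 (not isolated)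
Conditions: MeNH(OMe)·HCl, EDC·HCl, HOBt, N-methylmorpholine, DMF, 0 °C → rt, N2
Reagents that add atoms: N,O-dimethylhydroxylamine hydrochloride CNOC.Cl
Why: Carbodiimide/HOBt amide coupling, in which the free amine is far more nucleophilic than the catechol hydroxyls towards active ester 9, so that the phenols need no protection at this stage.

Step 5
Reactants: 10 3-(3,4-dihydroxyphenyl)-N-methoxy-N-methylpropanamide
Product: 11 3-[3,4-bis(methoxymethoxy)phenyl]-N-methoxy-N-methylpropanamide
Conditions: MOMCl (3 equiv), i-Pr2NEt, CH2Cl2, 0 °C → rt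
Reagents that add atoms: chloromethyl methyl ether COCCl
Why: Base-mediated O-alkylation of both phenols (Williamson type) with the highly reactive chloromethyl ether gives acetals that are inert to organolithium, fluoride and alkoxide reagents and fall only to acid.

Step 6
Reactants: 7 (Z)-tert-butyldimethyl{[2-methyl-4-(2,4,6-trifluorophenyl)but-2-en-1-yl]oxy}silane; 11 3-[3,4-bis(methoxymethoxy)phenyl]-N-methoxy-N-methylpropanamide
Product: 14 3-[3,4-bis(methoxymethoxy)phenyl]-1-{3-[(Z)-4-(tert-butyldimethylsilyloxy)-3-methylbut-2-en-1-yl]-2,4,6-trifluorophenyl}propan-1-one, via aryllithium 12 (not isolated), via lithium hemiaminal adduct 13 (not isolated)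
Conditions: n-BuLi (1.05 equiv), THF, −78 °C, 1 h; 11 in THF, −78 °C, 2 h; AcOH in THF, −78 °C → rt
Reagents that add atoms: none
Why: Directed ortho-lithiation takes the proton flanked by two fluorines (both such positions of 7 are equivalent), which at −78 °C is removed much faster than the benzylic–allylic CH2 protons, and the Weinreb ketone synthesis stops at chelate 13, which the cold acetic acid quench turns into the ketone before free lithium amide could attack the now activated C–F bonds.

Step 7
Reactants: 14 silyl ether ketone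
Product: 15 3-[3,4-bis(methoxymethoxy)phenyl]-1-{2,4,6-trifluoro-3-[(Z)-4-hydroxy-3-methylbut-2-en-1-yl]phenyl}propan-1-one
Conditions: HF·pyridine, pyridine, THF, 0 °C → rt
Reagents that add atoms: none
Why: Fluoride-mediated desilylation in an acidic pyridinium buffer frees the primary allylic alcohol without ever forming its alkoxide, so that no uncontrolled SNAr starts here, and the aryl MOM acetals, ketone and Z alkene are stable to it.

Step 8
Reactants: 15 3-[3,4-bis(methoxymethoxy)phenyl]-1-{2,4,6-trifluoro-3-[(Z)-4-hydroxy-3-methylbut-2-en-1-yl]phenyl}propan-1-one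
Product: 18 3-[3,4-bis(methoxymethoxy)phenyl]-1-(6,8-difluoro-3-methyl-2,5-dihydro-1-benzoxepin-7-yl)propan-1-one, via potassium alkoxide 16 (not isolated), via Meisenheimer adduct 17 (not isolated)
Conditions: t-BuOK (1.0 equiv, slow addition), 18-crown-6 (1.5 equiv), DMSO–THF 1:1, 0.01 M, 0 °C → rt
Reagents that add atoms: none
Why: Deprotonation gives a small equilibrium share of crown-separated potassium alkoxide 16 (most of the anion rests as the unreactive ketone enolate, which serves only as a reservoir); its oxygen adds to C9a to give Meisenheimer adduct 17, whose charge runs through C9, C5a and C7 into the ketone oxygen and is further stabilised by the fluorines on C6 and C8, and loss of fluoride restores the arene. This is the well-known intramolecular SNAr etherification of ketone-activated aryl fluorides by tethered alkoxides. The oxepine closes in a 7-exo-trig mode with respect to the C9a=C9 bond, and the Z alkene, which holds CH2O− and CH2Ar on the same side, removes the rotational freedom that usually makes seven-membered closure slow. No stereocentre results, because the sp3 C9a of 17 becomes planar again. The step needs attack at C9a–F (para) and not at the equally near C6–F (ortho): C6 is wedged between chain-bearing C5a and acyl-bearing C7 whereas C9a has only H-bearing C9 as its outer neighbour, and with K+ locked in the crown in DMSO no cation bridge from the ketone oxygen can guide the alkoxide to C6, so the bare alkoxide is instead repelled by the carbonyl lone pairs. One equivalent of base, which ends as KF, and high dilution keep C5–H removal and intermolecular arylation low.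

Step 9
Reactants: 18 3-[3,4-bis(methoxymethoxy)phenyl]-1-(6,8-difluoro-3-methyl-2,5-dihydro-1-benzoxepin-7-yl)propan-1-one
Product: 20 3-[3,4-bis(methoxymethoxy)phenyl]-1-[6,8-bis(4-methoxybenzyloxy)-3-methyl-2,5-dihydro-1-benzoxepin-7-yl]propan-1-one, via C8 monoether 19 (not isolated)
Conditions: 4-MeOC6H4CH2OH (6 equiv), NaH (5 equiv), toluene–THF 4:1, 0 °C → rt, then 80 °C
Reagents that add atoms: 4-methoxybenzyl alcohol COc1ccc(CO)cc1
Why: Twofold intermolecular SNAr ortho to the ketone, in which the sodium alkoxide stays an ion pair in the weakly polar medium, binds the ketone oxygen and is handed to the neighbouring C–F carbons, first the open C8 (19) and on heating the flanked C6, while this medium keeps enolisation and C5–H removal low and the MOM acetals and the O1 ether offer no leaving group that competes with fluoride.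

Step 10
Reactants: 20 bis-PMB ether
Product: 21 3-[3,4-bis(methoxymethoxy)phenyl]-1-(6,8-dihydroxy-3-methyl-2,5-dihydro-1-benzoxepin-7-yl)propan-1-one
Conditions: TFA (5 vol %), anisole (20 equiv), CH2Cl2, 0 °C, 30 min
Reagents that add atoms: none
Why: SN1 acidolysis of p-methoxybenzyl aryl ethers, in which the two ethers flank the ketone, whose protonation makes the chelated phenols good leaving groups, so that they should ionise at 0 °C well before the catechol MOM acetals (any MOM loss here is harmless), and anisole removes the benzyl cation by Friedel–Crafts alkylation before it can attack C9 or the catechol ring.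

Step 11
Reactants: 21 3-[3,4-bis(methoxymethoxy)phenyl]-1-(6,8-dihydroxy-3-methyl-2,5-dihydro-1-benzoxepin-7-yl)propan-1-one
Product: 22 3-(3,4-dihydroxyphenyl)-1-(6,8-dihydroxy-3-methyl-2,5-dihydro-1-benzoxepin-7-yl)propan-1-one (target)
Conditions: HCl (1.25 M in MeOH), MeOH–THF, 40 °C, Ar
Reagents that add atoms: none
Why: Acid-catalysed transacetalisation with methanol carries the CH2 units away as dimethoxymethane under conditions that trisubstituted alkenes and primary allylic aryl ethers tolerate, because O1 is a poorly basic vinylogous ester oxygen and the C6 hydroxyl cannot reach C3 while the oxepine is closed.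

Compound list
1 | prop-2-yn-1-ol (propargyl alcohol) | C#CCO | starting material
2 | (Z)-3-(bromomagnesio)-2-methylprop-2-en-1-olate, bromomagnesium salt (not isolated) | C/C(CO[Mg]Br)=C/[Mg]Br | intermediate
3 | (Z)-3-iodo-2-methylprop-2-en-1-ol | C/C(CO)=C/I | intermediate
4 | (Z)-tert-butyl[(3-iodo-2-methylprop-2-en-1-yl)oxy]dimethylsilane | C/C(CO[Si](C)(C)C(C)(C)C)=C/I | intermediate
5 | 2,4,6-trifluorobenzyl bromide | Fc1cc(F)c(CBr)c(F)c1 | starting material
6 | 2,4,6-trifluorobenzylzinc bromide (not isolated) | Fc1cc(F)c(C[Zn]Br)c(F)c1 | intermediate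
7 | (Z)-tert-butyldimethyl{[2-methyl-4-(2,4,6-trifluorophenyl)but-2-en-1-yl]oxy}silane | C/C(CO[Si](C)(C)C(C)(C)C)=C/Cc1c(F)cc(F)cc1F | intermediate
8 | 3-(3,4-dihydroxyphenyl)propanoic acid | OC(=O)CCc1ccc(O)c(O)c1 | starting material
9 | benzotriazol-1-yl 3-(3,4-dihydroxyphenyl)propanoate (not isolated) | O=C(CCc1ccc(O)c(O)c1)On1nnc2ccccc12 | intermediate
10 | 3-(3,4-dihydroxyphenyl)-N-methoxy-N-methylpropanamide | CON(C)C(=O)CCc1ccc(O)c(O)c1 | intermediate
11 | 3-[3,4-bis(methoxymethoxy)phenyl]-N-methoxy-N-methylpropanamide | CON(C)C(=O)CCc1ccc(OCOC)c(OCOC)c1 | intermediate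
12 | 3-[(Z)-4-(tert-butyldimethylsilyloxy)-3-methylbut-2-en-1-yl]-2,4,6-trifluorophenyllithium (not isolated) | C/C(CO[Si](C)(C)C(C)(C)C)=C/Cc1c(F)cc(F)c([Li])c1F | intermediate
13 | lithium hemiaminal adduct of 12 and 11 (not isolated) | C/C(CO[Si](C)(C)C(C)(C)C)=C/Cc1c(F)cc(F)c(C([O-])(CCc2ccc(OCOC)c(OCOC)c2)N(C)OC)c1F.[Li+] | intermediate
14 | 3-[3,4-bis(methoxymethoxy)phenyl]-1-{3-[(Z)-4-(tert-butyldimethylsilyloxy)-3-methylbut-2-en-1-yl]-2,4,6-trifluorophenyl}propan-1-one | C/C(CO[Si](C)(C)C(C)(C)C)=C/Cc1c(F)cc(F)c(C(=O)CCc2ccc(OCOC)c(OCOC)c2)c1F | intermediate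
15 | 3-[3,4-bis(methoxymethoxy)phenyl]-1-{2,4,6-trifluoro-3-[(Z)-4-hydroxy-3-methylbut-2-en-1-yl]phenyl}propan-1-one (key-step precursor) | C/C(CO)=C/Cc1c(F)cc(F)c(C(=O)CCc2ccc(OCOC)c(OCOC)c2)c1F | intermediate
16 | potassium alkoxide of 15 (not isolated) | C/C(C[O-])=C/Cc1c(F)cc(F)c(C(=O)CCc2ccc(OCOC)c(OCOC)c2)c1F.[K+] | intermediate
17 | Meisenheimer adduct, sp3 C9a bearing F and O1, charge on the ketone oxygen (not isolated) | CC1=CCC2=C(F)C(=C([O-])CCc3ccc(OCOC)c(OCOC)c3)C(F)=CC2(F)OC1.[K+] | intermediate
18 | 3-[3,4-bis(methoxymethoxy)phenyl]-1-(6,8-difluoro-3-methyl-2,5-dihydro-1-benzoxepin-7-yl)propan-1-one (key-step product) | CC1=CCc2c(cc(F)c(C(=O)CCc3ccc(OCOC)c(OCOC)c3)c2F)OC1 | intermediate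
19 | 3-[3,4-bis(methoxymethoxy)phenyl]-1-[6-fluoro-8-(4-methoxybenzyloxy)-3-methyl-2,5-dihydro-1-benzoxepin-7-yl]propan-1-one (not isolated) | CC1=CCc2c(cc(OCc4ccc(OC)cc4)c(C(=O)CCc3ccc(OCOC)c(OCOC)c3)c2F)OC1 | intermediate
20 | 3-[3,4-bis(methoxymethoxy)phenyl]-1-[6,8-bis(4-methoxybenzyloxy)-3-methyl-2,5-dihydro-1-benzoxepin-7-yl]propan-1-one | CC1=CCc2c(cc(OCc4ccc(OC)cc4)c(C(=O)CCc3ccc(OCOC)c(OCOC)c3)c2OCc5ccc(OC)cc5)OC1 | intermediate
21 | 3-[3,4-bis(methoxymethoxy)phenyl]-1-(6,8-dihydroxy-3-methyl-2,5-dihydro-1-benzoxepin-7-yl)propan-1-one | CC1=CCc2c(cc(O)c(C(=O)CCc3ccc(OCOC)c(OCOC)c3)c2O)OC1 | intermediate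
22 | 3-(3,4-dihydroxyphenyl)-1-(6,8-dihydroxy-3-methyl-2,5-dihydro-1-benzoxepin-7-yl)propan-1-one | CC1=CCc2c(cc(O)c(C(=O)CCc3ccc(O)c(O)c3)c2O)OC1 | target

Total step count: 11
Longest linear sequence: 9 steps (1, 2, 3, 6, 7, 8, 9, 10, 11)

Steps most likely to fail

1. Step 8.
What may go wrong:
- The alkoxide may add to the ortho C6–F instead of the para C9a–F.
- The ketone is twisted by its two ortho fluorines, so it may transmit too little para activation.
- The substrate may stay parked as its enolate.
- Removal of C5–H may trigger alkene migration or a 1,4-elimination that reopens the new ether.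
- The two closure modes should be easy to tell apart: the aromatic proton of 18 has one neighbouring fluorine, and that of the isomer has two.

Fallback, from 7 back to 18: the ring is closed before the ketone is in place. HF·pyridine frees (Z)-2-methyl-4-(2,4,6-trifluorophenyl)but-2-en-1-ol F1. In F1 the two fluorines next to the chain are equivalent by symmetry. Alkoxide SNAr (NaH, DMF, 25–60 °C) is activated only by the two meta fluorines, as in alkoxide substitutions of 1,3,5-trifluorobenzene, and can lead only to 6,8-difluoro-3-methyl-2,5-dihydro-1-benzoxepine F2. n-BuLi in THF at −78 °C then removes C7–H, the one proton between two fluorines, to give 6,8-difluoro-3-methyl-2,5-dihydro-1-benzoxepin-7-yllithium F3. This adds to 11 to give the lithium hemiaminal adduct F4, and a cold acetic acid quench delivers 18.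

2. Step 9.
What may go wrong:
- The second displacement may stall at the crowded and by then electron-rich C6.
- Forcing it with hot alkoxide invites removal of C5–H, followed by alkene migration into conjugation or 1,4-elimination across C5–C2.
- Hot benzylic alkoxide may also transfer hydride to the ketone.

Fallback, from 18 back to 21: one equivalent of sodium 4-methoxybenzyl oxide at 0 °C → rt is used, so that monoether 19 is isolated. The remaining C6–F is then replaced by the weakly basic α-effect anion of (E)-benzaldehyde oxime (K2CO3, DMSO, 60–80 °C), which acts as a hydroxide surrogate rather than an alkoxide. The O-aryl benzaldoxime F5 loses benzonitrile in the same flask and gives the C6 phenol, 3-[3,4-bis(methoxymethoxy)phenyl]-1-[6-hydroxy-8-(4-methoxybenzyloxy)-3-methyl-2,5-dihydro-1-benzoxepin-7-yl]propan-1-one F6. TFA/anisole as in step 10 then leads to 21.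

3. Step 6.
What may go wrong:
- The stabilised, hindered aryllithium may add too slowly to the amide at the low temperature needed to prevent loss of LiF (aryne formation).
- Proton transfer from the amide α-CH2 or from the benzylic–allylic CH2 would return starting materials.

Fallback, from 11 and 7 back to 14: amide 11 is reduced with DIBAL-H (THF, −78 °C) to 3-[3,4-bis(methoxymethoxy)phenyl]propanal F7. This much faster electrophile captures aryllithium 12 at −78 °C to give the racemic secondary benzylic alcohol F8, whose carbinol centre is erased when Dess–Martin periodinane (CH2Cl2, NaHCO3, rt) oxidises it to 14.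

Further compounds
F1 | step 8 | (Z)-2-methyl-4-(2,4,6-trifluorophenyl)but-2-en-1-ol | C/C(CO)=C/Cc1c(F)cc(F)cc1F
F2 | step 8 | 6,8-difluoro-3-methyl-2,5-dihydro-1-benzoxepine | CC1=CCc2c(cc(F)cc2F)OC1
F3 | step 8 | 6,8-difluoro-3-methyl-2,5-dihydro-1-benzoxepin-7-yllithium | CC1=CCc2c(cc(F)c([Li])c2F)OC1
F4 | step 8 | lithium hemiaminal adduct of F3 and 11 | CC1=CCc2c(cc(F)c(C([O-])(CCc3ccc(OCOC)c(OCOC)c3)N(C)OC)c2F)OC1.[Li+]
F5 | step 9 | O-aryl (E)-benzaldoxime at C6 of the 8-(4-methoxybenzyloxy) ketone | CC1=CCc2c(cc(OCc4ccc(OC)cc4)c(C(=O)CCc3ccc(OCOC)c(OCOC)c3)c2O/N=C/c5ccccc5)OC1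
F6 | step 9 | 3-[3,4-bis(methoxymethoxy)phenyl]-1-[6-hydroxy-8-(4-methoxybenzyloxy)-3-methyl-2,5-dihydro-1-benzoxepin-7-yl]propan-1-one | CC1=CCc2c(cc(OCc4ccc(OC)cc4)c(C(=O)CCc3ccc(OCOC)c(OCOC)c3)c2O)OC1
F7 | step 6 | 3-[3,4-bis(methoxymethoxy)phenyl]propanal | O=CCCc1ccc(OCOC)c(OCOC)c1
F8 | step 6 | 3-[3,4-bis(methoxymethoxy)phenyl]-1-{3-[(Z)-4-(tert-butyldimethylsilyloxy)-3-methylbut-2-en-1-yl]-2,4,6-trifluorophenyl}propan-1-ol (racemic) | C/C(CO[Si](C)(C)C(C)(C)C)=C/Cc1c(F)cc(F)c(C(O)CCc2ccc(OCOC)c(OCOC)c2)c1F
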